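**Strategy.** Ring B is disconnected across C7–C8 and C9–C10, so everything rests on one catalytic enantioselective Diels–Alder reaction. The diene C7=C6–C5(OSi)=C10 comes from ethyl vinyl ketone. The dienophile is an (E)-2-methyl-2-enal made from (S)-citronellol, which already holds C8, C9 and C11–C17 and whose formyl group is a masked C8 hydroxyl. In one operation the cycloaddition closes ring B and sets the quaternary C8 and C9. It exploits the trans relation between the C8 oxygen and the C9 side chain on the C7–C8–C9–C10 edge of ring B, with C5 para to C8. Baeyer–Villiger excision, Robinson annulation of ring A and reductive hydroxymethylation at C4 follow.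

Key step: step 4

Remark: atoms are named by labdane numbering (C1–C20); "labdane" in names denotes the skeleton only, and the target belongs to the ent-labdane series, (4S,5S,8S,9S,10R,13S).

Assumption: by the usual model for 2-substituted enals bound to a protonated oxazaborolidine (formyl C–H···O contact, s-trans enal, one face shielded by a phenyl group), the (R)-prolinol-derived catalyst is taken to expose the C8 Si face; if the sense were opposite, the antipodal catalyst would be used and nothing else changes.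

**Step 1**
Reactants: 1 (S)-citronellol
Product: 2 (S)-triisopropyl[(3,7-dimethyloct-6-en-1-yl)oxy]silane
Conditions: TIPSCl, imidazole, DMF, 0 °C to rt
Reagents that add atoms: triisopropylsilyl chloride CC(C)[Si](Cl)(C(C)C)C(C)C
Why: Silyl ether formation at the only hydroxyl; the triisopropylsilyl group is chosen because it should survive the Lewis acid, peracid, alkoxide and dissolving-metal steps, and C13 is untouched.

**Step 2**
Reactants: 2 (S)-triisopropyl[(3,7-dimethyloct-6-en-1-yl)oxy]silane
Product: 4 (S,E)-2,6-dimethyl-8-(triisopropylsilyloxy)oct-2-enal, via allylic alcohol 3 (not isolated)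
Conditions: SeO2 (cat.), t-BuOOH (aq.), salicylic acid (cat.), CH2Cl2, rt; then MnO2, CH2Cl2, rt on the crude mixture
Reagents that add atoms: tert-butyl hydroperoxide CC(C)(C)OO (terminal oxygen source); selenium dioxide O=[Se]=O (catalytic oxygen carrier)
Why: Allylic oxidation by SeO2 (ene reaction then [2,3]-sigmatropic shift) attacks the (E)-methyl group of the trisubstituted alkene selectively, and MnO2 then oxidises the allylic alcohol to the (E)-enal without touching the silyl ether.

**Step 3**
Reactants: 5 pent-1-en-3-one (ethyl vinyl ketone)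
Product: 6 (Z)-tert-butyldimethyl(penta-1,3-dien-3-yloxy)silane
Conditions: TBSOTf, Et3N, Et2O, 0 °C
Reagents that add atoms: tert-butyldimethylsilyl trifluoromethanesulfonate CC(C)(C)[Si](C)(C)OS(=O)(=O)C(F)(F)F
Why: Soft enolisation and O-silylation of the vinyl ketone (silyl enol ether formation) gives the 2-siloxydiene, the (Z)-enol ether with the methyl group on the outside of the diene being favoured.

**Step 4**
Reactants: 4 (S,E)-2,6-dimethyl-8-(triisopropylsilyloxy)oct-2-enal; 6 (Z)-tert-butyldimethyl(penta-1,3-dien-3-yloxy)silane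
Product: 8 (1S,2S,3S)-1,3-dimethyl-2-[(3S)-3-methyl-5-(triisopropylsilyloxy)pentyl]-4-oxocyclohexane-1-carbaldehyde, via silyl enol ether 7 (not isolated)
Conditions: (R)-tetrahydro-1-(2-methylphenyl)-3,3-diphenyl-1H,3H-pyrrolo[1,2-c][1,3,2]oxazaborole (20 mol %), HNTf2 (18 mol %), CH2Cl2, −78 to −40 °C; then 1 M HCl, THF, 0 °C
Reagents that add atoms: none
Why: The protonated oxazaborolidine binds the formyl group of 4 and the 2-siloxydiene 6 adds in a concerted but asynchronous normal-demand [4+2] cycloaddition, in which bonding of the siloxy-activated terminus C10 to the β-carbon C9 runs ahead and the C7–C8 bond to the α-carbon completes ring B. The closest known reaction type is the cationic-oxazaborolidine-catalysed Diels–Alder reaction of 2-methyl-substituted enals with 2-siloxybutadienes. Ring B closes as a six-membered carbocycle by suprafacial addition on both partners, with para regiochemistry (C5–OSi 1,4 to the formyl-bearing C8) imposed by the siloxy group, which outweighs the terminal methyl. The C8/C9 relative configuration (formyl, later oxygen, trans to the side chain; C17 cis to it) is a stereospecific consequence of the (E)-enal geometry, and the absolute configuration comes from the catalyst, which shields the C8 Re face so that the diene adds to the Si face; C10 (endo or exo approach) is of no consequence because it is enolised in step 6, and C13 is a spectator. The step needs chemoselectivity for the C=C over the C=O bond of the enal, secured by the α-methyl group and the hindered silyl enol ether, and regioselectivity, secured by the siloxy group of the diene. Acidic work-up hydrolyses enol ether 7 to ketone 8 without touching the primary silyl ether.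

**Step 5**
Reactants: 8 (1S,2S,3S)-1,3-dimethyl-2-[(3S)-3-methyl-5-(triisopropylsilyloxy)pentyl]-4-oxocyclohexane-1-carbaldehyde
Product: 10 (2S,3S,4S)-4-hydroxy-2,4-dimethyl-3-[(3S)-3-methyl-5-(triisopropylsilyloxy)pentyl]cyclohexan-1-one, via formate 9 (not isolated)
Conditions: m-CPBA (1.1 equiv), NaHCO3, CH2Cl2, 0 °C; then K2CO3 (cat.), MeOH, rt
Reagents that add atoms: 3-chloroperbenzoic acid OOC(=O)c1cccc(Cl)c1
Why: Baeyer–Villiger oxidation: the aldehyde should add peracid faster than the saturated ring ketone and the tertiary C8 should migrate with retention in preference to hydrogen, so the formate and, after methanolysis, the C8 alcohol keep the configuration set in step 4.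

**Step 6**
Reactants: 10 (2S,3S,4S)-4-hydroxy-2,4-dimethyl-3-[(3S)-3-methyl-5-(triisopropylsilyloxy)pentyl]cyclohexan-1-one; 5 pent-1-en-3-one
Product: 13 (4aS,5S,6S)-6-hydroxy-1,4a,6-trimethyl-5-[(3S)-3-methyl-5-(triisopropylsilyloxy)pentyl]-4,4a,5,6,7,8-hexahydronaphthalen-2(3H)-one, via Michael adduct 11 (not isolated), via ketol 12 (not isolated)
Conditions: KOH (cat.), MeOH, 0 °C to rt, then reflux
Reagents that add atoms: none
Why: Robinson annulation (Michael addition then aldol condensation): the more substituted, thermodynamic enolate at C10 should add to the vinyl ketone on the β face, away from the C9 side chain and the C8 methyl on the α face, which sets the quaternary C10 with C20 cis to the side chain, and C4 then condenses onto C5.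

**Step 7**
Reactants: 13 (4aS,5S,6S)-6-hydroxy-1,4a,6-trimethyl-5-[(3S)-3-methyl-5-(triisopropylsilyloxy)pentyl]-4,4a,5,6,7,8-hexahydronaphthalen-2(3H)-one
Product: 15 (4S,5S,8S,9S,10R,13S)-8,18-dihydroxy-15-(triisopropylsilyloxy)labdan-3-one, via dilithium enolate 14 (not isolated)
Conditions: Li, NH3(l)/THF, t-BuOH (1 equiv), −78 °C; isoprene; NH3 evaporated; CH2O (gas, from paraformaldehyde), THF, −78 °C; aq. NH4Cl
Reagents that add atoms: formaldehyde C=O
Why: Dissolving-metal reduction of the enone with reductive alkylation: axial protonation at C5 gives the trans-fused lithium enolate (H-5 anti to C20), and formaldehyde is taken up at C4 on the face remote from the angular C20 methyl, which places the hydroxymethyl group equatorial (C18) and the methyl axial (aldol addition to a regiospecific enolate).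

**Step 8**
Reactants: 15 (4S,5S,8S,9S,10R,13S)-8,18-dihydroxy-15-(triisopropylsilyloxy)labdan-3-one
Product: 16 3-(4-methylbenzenesulfonyl)hydrazone of 15 (stereocentres as in 15)
Conditions: TsNHNH2, EtOH, AcOH (cat.), 60 °C
Reagents that add atoms: 4-methylbenzenesulfonohydrazide Cc1ccc(cc1)S(=O)(=O)NN
Why: Hydrazone condensation under weak acid, which a neopentyl ketone should still undergo with the small hydrazide and which avoids the retro-aldol loss of formaldehyde that basic conditions would cause.

**Step 9**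
Reactants: 16 3-(4-methylbenzenesulfonyl)hydrazone of 15
Product: 17 (4S,5S,8S,9S,10R,13S)-15-(triisopropylsilyloxy)labdane-8,18-diol
Conditions: catecholborane (excess), CHCl3, 0 °C to rt; then NaOAc·3H2O, reflux
Reagents that add atoms: none
Why: Tosylhydrazone reduction with catecholborane followed by acetate-induced loss of sulfinate and dinitrogen (a mild Wolff–Kishner-type deoxygenation) should turn C3 into a methylene group without a base strong enough for retro-aldol cleavage, and no stereocentre is affected.

**Step 10**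
Reactants: 17 (4S,5S,8S,9S,10R,13S)-15-(triisopropylsilyloxy)labdane-8,18-diol; 18 angelic acid [(Z)-2-methylbut-2-enoic acid]
Product: 20 (4S,5S,8S,9S,10R,13S)-8-hydroxy-15-(triisopropylsilyloxy)labdan-18-yl (Z)-2-methylbut-2-enoate, via mixed anhydride 19 (not isolated)
Conditions: 2,4,6-trichlorobenzoyl chloride, Et3N, toluene, rt; then 17, toluene, 80 °C
Reagents that add atoms: none
Why: Yamaguchi-type esterification through the mixed anhydride should acylate the primary neopentyl C18 hydroxyl and leave the tertiary C8 hydroxyl, and the absence of a nucleophilic acyl-transfer catalyst should preserve the (Z)-geometry of the angelate.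

**Step 11**
Reactants: 20 (4S,5S,8S,9S,10R,13S)-8-hydroxy-15-(triisopropylsilyloxy)labdan-18-yl (Z)-2-methylbut-2-enoate
Product: 21 (4S,5S,8S,9S,10R,13S)-8,15-dihydroxylabdan-18-yl (Z)-2-methylbut-2-enoate
Conditions: HF·pyridine, THF/pyridine, 0 °C to rt
Reagents that add atoms: none
Why: Fluoride-mediated desilylation of the primary silyl ether under buffered, weakly acidic conditions that should leave the angelate ester and the tertiary alcohol untouched.

**Step 12**
Reactants: 21 (4S,5S,8S,9S,10R,13S)-8,15-dihydroxylabdan-18-yl (Z)-2-methylbut-2-enoate; 22 Meldrum's acid (2,2-dimethyl-1,3-dioxane-4,6-dione)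
Product: 23 3-{[(4S,5S,8S,9S,10R,13S)-8-hydroxy-18-[(Z)-2-methylbut-2-enoyloxy]labdan-15-yl]oxy}-3-oxopropanoic acid (CNP0286290.1)
Conditions: toluene, 90 °C
Reagents that add atoms: none
Why: Thermal acylation of the alcohol by Meldrum's acid (ring opening with loss of acetone) gives the malonic half ester directly, and only the primary C15 hydroxyl should be reactive enough while the tertiary C8 hydroxyl stays free.

**Compound list**

1 | (S)-citronellol [(S)-3,7-dimethyloct-6-en-1-ol] | CC(C)=CCC[C@H](C)CCO | starting material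
2 | (S)-triisopropyl[(3,7-dimethyloct-6-en-1-yl)oxy]silane | CC(C)=CCC[C@H](C)CCO[Si](C(C)C)(C(C)C)C(C)C | intermediate
3 | (S,E)-2,6-dimethyl-8-(triisopropylsilyloxy)oct-2-en-1-ol | OC/C(C)=C/CC[C@H](C)CCO[Si](C(C)C)(C(C)C)C(C)C | intermediate
4 | (S,E)-2,6-dimethyl-8-(triisopropylsilyloxy)oct-2-enal | O=C/C(C)=C/CC[C@H](C)CCO[Si](C(C)C)(C(C)C)C(C)C | intermediate
5 | pent-1-en-3-one (ethyl vinyl ketone) | CCC(=O)C=C | starting material
6 | (Z)-tert-butyldimethyl(penta-1,3-dien-3-yloxy)silane | C=C/C(O[Si](C)(C)C(C)(C)C)=C/C | intermediate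
7 | (1S,2S,3S)-4-(tert-butyldimethylsilyloxy)-1,3-dimethyl-2-[(3S)-3-methyl-5-(triisopropylsilyloxy)pentyl]cyclohex-4-ene-1-carbaldehyde (formyl trans to the side chain; C3 methyl drawn trans, this centre is erased in step 6) | C[C@@H]1C(O[Si](C)(C)C(C)(C)C)=CC[C@](C)(C=O)[C@H]1CC[C@H](C)CCO[Si](C(C)C)(C(C)C)C(C)C | intermediate
8 | (1S,2S,3S)-1,3-dimethyl-2-[(3S)-3-methyl-5-(triisopropylsilyloxy)pentyl]-4-oxocyclohexane-1-carbaldehyde | C[C@@H]1C(=O)CC[C@](C)(C=O)[C@H]1CC[C@H](C)CCO[Si](C(C)C)(C(C)C)C(C)C | intermediate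
9 | (1S,2S,3S)-1,3-dimethyl-2-[(3S)-3-methyl-5-(triisopropylsilyloxy)pentyl]-4-oxocyclohexyl formate | C[C@@H]1C(=O)CC[C@](C)(OC=O)[C@H]1CC[C@H](C)CCO[Si](C(C)C)(C(C)C)C(C)C | intermediate
10 | (2S,3S,4S)-4-hydroxy-2,4-dimethyl-3-[(3S)-3-methyl-5-(triisopropylsilyloxy)pentyl]cyclohexan-1-one | C[C@@H]1C(=O)CC[C@](C)(O)[C@H]1CC[C@H](C)CCO[Si](C(C)C)(C(C)C)C(C)C | intermediate
11 | (2S,3S,4S)-4-hydroxy-2,4-dimethyl-3-[(3S)-3-methyl-5-(triisopropylsilyloxy)pentyl]-2-(3-oxopentyl)cyclohexan-1-one | CCC(=O)CC[C@]1(C)C(=O)CC[C@](C)(O)[C@H]1CC[C@H](C)CCO[Si](C(C)C)(C(C)C)C(C)C | intermediate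
12 | bicyclic ketol: (4aS,5S,6S)-6,8a-dihydroxy-1,4a,6-trimethyl-5-[(3S)-3-methyl-5-(triisopropylsilyloxy)pentyl]octahydronaphthalen-2(1H)-one (C1 and C8a configuration immaterial, lost on dehydration) | O=C1CC[C@]2(C)C(O)(C1C)CC[C@](C)(O)[C@H]2CC[C@H](C)CCO[Si](C(C)C)(C(C)C)C(C)C | intermediate
13 | (4aS,5S,6S)-6-hydroxy-1,4a,6-trimethyl-5-[(3S)-3-methyl-5-(triisopropylsilyloxy)pentyl]-4,4a,5,6,7,8-hexahydronaphthalen-2(3H)-one | O=C1CC[C@]2(C)C(=C1C)CC[C@](C)(O)[C@H]2CC[C@H](C)CCO[Si](C(C)C)(C(C)C)C(C)C | intermediate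
14 | trans-fused dilithium species: lithium C3 enolate (C3=C4) with lithium C8 alkoxide, H-5 anti to C20 | CC1=C(O[Li])CC[C@]2(C)[C@@H]1CC[C@](C)(O[Li])[C@H]2CC[C@H](C)CCO[Si](C(C)C)(C(C)C)C(C)C | intermediate
15 | (4S,5S,8S,9S,10R,13S)-8,18-dihydroxy-15-(triisopropylsilyloxy)labdan-3-one | OC[C@@]1(C)C(=O)CC[C@]2(C)[C@@H]1CC[C@](C)(O)[C@H]2CC[C@H](C)CCO[Si](C(C)C)(C(C)C)C(C)C | intermediate
16 | 3-(4-methylbenzenesulfonyl)hydrazone of 15 (stereocentres as in 15; C=N geometry not defined) | OC[C@@]1(C)C(=NNS(=O)(=O)c3ccc(C)cc3)CC[C@]2(C)[C@@H]1CC[C@](C)(O)[C@H]2CC[C@H](C)CCO[Si](C(C)C)(C(C)C)C(C)C | intermediate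
17 | (4S,5S,8S,9S,10R,13S)-15-(triisopropylsilyloxy)labdane-8,18-diol | OC[C@@]1(C)CCC[C@]2(C)[C@@H]1CC[C@](C)(O)[C@H]2CC[C@H](C)CCO[Si](C(C)C)(C(C)C)C(C)C | intermediate
18 | angelic acid [(Z)-2-methylbut-2-enoic acid] | C/C=C(/C)C(=O)O | starting material
19 | (Z)-2-methylbut-2-enoic 2,4,6-trichlorobenzoic anhydride | C/C=C(/C)C(=O)OC(=O)c1c(Cl)cc(Cl)cc1Cl | intermediate
20 | (4S,5S,8S,9S,10R,13S)-8-hydroxy-15-(triisopropylsilyloxy)labdan-18-yl (Z)-2-methylbut-2-enoate | C/C=C(/C)C(=O)OC[C@@]1(C)CCC[C@]2(C)[C@@H]1CC[C@](C)(O)[C@H]2CC[C@H](C)CCO[Si](C(C)C)(C(C)C)C(C)C | intermediate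
21 | (4S,5S,8S,9S,10R,13S)-8,15-dihydroxylabdan-18-yl (Z)-2-methylbut-2-enoate | C/C=C(/C)C(=O)OC[C@@]1(C)CCC[C@]2(C)[C@@H]1CC[C@](C)(O)[C@H]2CC[C@H](C)CCO | intermediate
22 | Meldrum's acid (2,2-dimethyl-1,3-dioxane-4,6-dione) | CC1(C)OC(=O)CC(=O)O1 | starting material
23 | 3-{[(4S,5S,8S,9S,10R,13S)-8-hydroxy-18-[(Z)-2-methylbut-2-enoyloxy]labdan-15-yl]oxy}-3-oxopropanoic acid (CNP0286290.1) | C/C=C(/C)C(=O)OC[C@@]1(C)CCC[C@]2(C)[C@@H]1CC[C@](C)(O)[C@H]2CC[C@H](C)CCOC(=O)CC(=O)O | target

**Step count.** Total: 12 steps. Longest linear sequence: 11 steps (steps 1, 2 and 4–12 from (S)-citronellol; step 3 is a one-step branch).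

**Steps most likely to fail**

Step 4. The trisubstituted, β-alkylated enal may react too slowly with the simple siloxydiene, the diene may add in a Mukaiyama-type fashion without ring closure, or facial discrimination by the catalyst may be insufficient. The fallback sets out from 4 and comes back at 8, using a more reactive diene class and a different chiral Lewis acid. Conjugate addition of dimethylamine to commercial pent-1-yn-3-one gives (E)-1-(dimethylamino)pent-1-en-3-one F1, and KHMDS/TBSCl converts it into (1E,3Z)-3-(tert-butyldimethylsilyloxy)-N,N-dimethylpenta-1,3-dien-1-amine F2. Its cycloaddition with 4, catalysed by the chromium chloride complex of N,N'-bis(3,5-di-tert-butylsalicylidene)cyclohexane-1,2-diamine (trivalent chromium; the salen enantiomer that delivers the C8 Si-face adduct), gives the amino cycloadduct F3, again with the C7–C8 bond closing ring B. Dilute HCl hydrolyses the enol ether and eliminates dimethylamine to the enone aldehyde F4, and hydrogenation of its C6=C7 bond (H2, Pd/C, EtOAc) gives 8.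

Step 5. The peracid may also attack the ring ketone (ring expansion to a lactone), or hydrogen may migrate instead of C8 to give the acid. The fallback sets out from 7, which is isolated by neutral work-up instead of being hydrolysed, and comes back at 10; it masks the ring carbonyl as a conjugated enone, which is inert to peracid. Saegusa–Ito oxidation of 7 (Pd(OAc)2, MeCN) gives the enone aldehyde F4. Baeyer–Villiger oxidation (m-CPBA, NaHCO3) then gives the enone formate F5, and methanolysis (K2CO3, MeOH) the hydroxy enone F6. Hydrogenation over chlorotris(triphenylphosphine)rhodium, RhCl(PPh3)3, chosen to avoid hydrogenolysis of the tertiary allylic alcohol, gives 10.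

Step 6. The vinyl ketone may be taken up at the less hindered C6 position instead of C10, or the facial selectivity at C10 may erode. The fallback sets out from 10 and comes back at 13, using a regiodefined enol ether instead of an equilibrating enolate. Silylation under equilibrating conditions (TMSCl, NaI, Et3N, MeCN) gives the more substituted bis(trimethylsilyl) compound F7 (C5=C10 enol ether, C8 silyl ether), which can be purified. Mukaiyama–Michael addition to ethyl vinyl ketone (TiCl4/Ti(OiPr)4, CH2Cl2, −78 °C) gives the diketone F8 with the quaternary C10 in place. KOH in MeOH at reflux then effects aldol condensation and cleaves the tertiary silyl ether to give 13.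

Further compounds
F1 | step 4 | (E)-1-(dimethylamino)pent-1-en-3-one | CCC(=O)/C=C/N(C)C
F2 | step 4 | (1E,3Z)-3-(tert-butyldimethylsilyloxy)-N,N-dimethylpenta-1,3-dien-1-amine | C/C=C(O[Si](C)(C)C(C)(C)C)/C=C/N(C)C
F3 | step 4 | 4-(tert-butyldimethylsilyloxy)-6-(dimethylamino)-1,3-dimethyl-2-[(3S)-3-methyl-5-(triisopropylsilyloxy)pentyl]cyclohex-4-ene-1-carbaldehyde (C1–C3 as in 7; C6 not defined) | C[C@@H]1C(O[Si](C)(C)C(C)(C)C)=CC(N(C)C)[C@](C)(C=O)[C@H]1CC[C@H](C)CCO[Si](C(C)C)(C(C)C)C(C)C
F4 | step 4 | (1S,2S,3S)-1,3-dimethyl-2-[(3S)-3-methyl-5-(triisopropylsilyloxy)pentyl]-4-oxocyclohex-5-ene-1-carbaldehyde | C[C@@H]1C(=O)C=C[C@](C)(C=O)[C@H]1CC[C@H](C)CCO[Si](C(C)C)(C(C)C)C(C)C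
F5 | step 5 | formate ester of F6 (configuration as in 9) | C[C@@H]1C(=O)C=C[C@](C)(OC=O)[C@H]1CC[C@H](C)CCO[Si](C(C)C)(C(C)C)C(C)C
F6 | step 5 | (4S,5S,6S)-4-hydroxy-4,6-dimethyl-5-[(3S)-3-methyl-5-(triisopropylsilyloxy)pentyl]cyclohex-2-en-1-one | C[C@@H]1C(=O)C=C[C@](C)(O)[C@H]1CC[C@H](C)CCO[Si](C(C)C)(C(C)C)C(C)C
F7 | step 6 | bis(trimethylsilyl) derivative of 10: C5=C10 trimethylsilyl enol ether with C8 trimethylsilyl ether | CC1=C(O[Si](C)(C)C)CC[C@](C)(O[Si](C)(C)C)[C@H]1CC[C@H](C)CCO[Si](C(C)C)(C(C)C)C(C)C
F8 | step 6 | C8 trimethylsilyl ether of Michael adduct 11 | CCC(=O)CC[C@]1(C)C(=O)CC[C@](C)(O[Si](C)(C)C)[C@H]1CC[C@H](C)CCO[Si](C(C)C)(C(C)C)C(C)C
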